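None of the constants is given, but one can be read from the runs: that of starting material + target <-> idle adduct. What stands first is the problem.

in all of them: starting material 1.9 M
- Tuesday's: reagent 0.50 equiv; free catalyst 5 mol%; run made earlier
- Sunday's: reagent 0.50 equiv; free catalyst 20 mol%; run made earlier
- flask: reagent 0.500 equiv; free catalyst 9.9 mol%; time 15 min
- Tuesday's (time / min: idle adduct / %, target / %): 3.00: 8.7, 6.4; 6.00: 16.5, 12.0; 10.0: 24.4, 20.4; 12.0: 28.0, 23.0; 15.0: 32.3, 29.1
- Sunday's (time / min: idle adduct / %, target / %): 1.33: 8.3, 7.3; 4.00: 30.7, 26.7; 8.00: 36.4, 42.4; 10.0: 35.4, 46.7; 15.0: 38.0, 48.7

(standard deviation of a reading: 1 percentage point)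
- amount of idle adduct in percent of the starting material charged, at 50 s, 4.0 min and 15 min
- percent here means starting material units held: one idle adduct counts as two
- what is said of target includes idle adduct
- what was read earlier has a scatter of 1 percentage point, one standard deviation
- steps that have been proposed: starting material + free catalyst <-> catalyst intermediate A; catalyst intermediate D -> free catalyst + target; catalyst intermediate B -> by-product + catalyst intermediate C; reagent + catalyst intermediate A <-> catalyst intermediate B; reagent + target -> over-reaction product; starting material + target <-> idle adduct; catalyst intermediate C -> catalyst intermediate D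
- in an amount of target, one idle adduct counts as one target

Suppose this step keeps up with the target. With a the idle adducts per starting material charged, p the target as counted (adduct included) and c₀ the starting concentration of starting material, the free target is p − a and the free starting material is 1 − p − a. Then

c(idle adduct) / [c(starting material) · c(target)] = a / [(1 − p − a)(p − a) · c₀]

Tuesday's last reading gives 1.20 L mol⁻¹, Sunday's 1.04 L mol⁻¹.

The objection: these readings differ, and our balance counts starting material held on the catalyst as free, which should weigh more at Sunday's higher loading. This flask's loading lies between the two, so we take the mean, 1.12 L mol⁻¹, the association quotient; with c₀ it makes b = 2.13. The percent asked is then 2a, from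

a = b(1 − p − a)(p − a)

The end state comes first. Each turn of the cycle spends one reagent, so in this flask reagent is the limiting reagent and we expect p to stop near 0.5, which gives 39.3% of adduct.

Now the pace. Tuesday's mean rate is 0.0194 min⁻¹, Sunday's to 4.00 min is 0.0668 min⁻¹, and a power law in the loading gives 0.0357 min⁻¹ here.

But a straight line reaches 53.6% at 15 min, more than the cap. So we rescale the clock: 15 min here matches 8.01 min on Sunday, where target read 42.4%, and the rule gives 38.2%.

At 4.0 min in this flask, our p = 14.3% gives 17.7%.

Early on, a rate averaged from zero is open to doubt: Sunday's first two readings extrapolate back to a lag of 0.325 min. Carrying that read lag over to this flask as an estimate, we get p = 1.81% and 2.44% at 50 s.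

The forecast says 3.5%, 19.3% and 37%, differing from ours at each point, and holds that “the adduct is essentially at equilibrium after a lag of about a minute”.

The flask gives 2.18%, 19.1% and 37.4%.

    starting material + free catalyst ⇌ catalyst intermediate A (K = 0.940 L mol⁻¹, k = 0.0190 L mol⁻¹ s⁻¹)
    catalyst intermediate D → free catalyst + target (k = 1.10 s⁻¹)
    catalyst intermediate B → by-product + catalyst intermediate C (k = 0.260 s⁻¹)
    reagent + catalyst intermediate A ⇌ catalyst intermediate B (K = 0.890 L mol⁻¹, k = 0.100 L mol⁻¹ s⁻¹)
    reagent + target → over-reaction product (k = 2.30 × 10⁻⁴ L mol⁻¹ s⁻¹)
    starting material + target ⇌ idle adduct, settled at all times (K = 1.20 L mol⁻¹)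
    catalyst intermediate C → catalyst intermediate D (k = 0.0170 s⁻¹)

In this flask, from 1.50 min to 15.0 min, reagent fell from 81.0% to 8.69% of its charge and catalyst intermediate C from 46.1% to 11.3% of the catalyst, while target rose from 4.55% to 43.2%. Alongside it, starting material + target <-> idle adduct carried idle adduct from 6.03% to 37.4%. This flask's target put into the quotient gives 38.4% against 37.4%. Sunday's target at 4.00 min gives 29.6% against the 30.7% read.

Readings and results were computed with constants of no real substance; the scatter is artificial.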